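## The problem

The target is a 2,3-dihydro-4H-furo[3,2-c]pyran-4-one. A dihydrofuran (ring B: O1, C2, C3, C3a, C7a) is fused through C3a=C7a to a 2-pyranone (ring C: C3a, C4, O5, C6, C7, C7a). C2 carries a catechol (ring A), C3 a 4-hydroxy-2-pyranon-6-yl group (ring D, primed atoms) and C6 an (E)-4-hydroxystyryl group. The stereocentres C2 and C3 are adjacent, trans and both S. Trans is the thermodynamic arrangement, so either centre can correct the other through a reversible process, but the absolute configuration needs an external control element. C3–H lies between C3a and C6', and O1 is the oxygen of a vinylogous acid, so base can open ring B by E1cB elimination and erase both centres at once. The C2–O1 bond is a para-oxygenated benzylic ether that can ionise under strong acid. The catechol is oxidation-sensitive, both pyranones are opened by hard nucleophiles, the styryl alkene excludes hydrogenolysis, and the ring D hydroxyl is as acidic as a carboxylic acid. The feature that invites a late construction of ring C is that the lactone carbon C4 sits on C3a while C7a is an oxygen-bearing sp2 carbon. In a 4,5-dihydrofuran-3-carboxylic acid the carboxyl group is therefore cis to the vinylic C7a–H bond and can direct its metalation, and the missing C7–C6 unit with its styryl group is a cinnamoyl carbene equivalent.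

## Retrosynthesis

Protecting groups. Target 30 is traced to its tris-silyl ether 29 (three O–Si bonds). Triisopropylsilyl aryl ethers tolerate the hydroxide, amine, Lewis-acid and weakly acidic steps of the route and leave with buffered fluoride. Hydrogenolysis (styryl alkene) and Lewis-acid dealkylation (C2–O1 bond) are thereby avoided. The forward step must be run buffered so that no phenoxide para to C2 expels O1.

Ring D. In 29 the O1'–C2' bond is cut to the acyl dioxinone 27, which on heating gives an acylketene that the ketone enol captures. Compound 27 is the oxidised form of aldol 26, and in 26 the C5'–C6' bond is cut to aldehyde 23 and silyl dienol ether 25 (made from dioxinone 24). A basic acetoacetate dianion route was set aside because of the C3–H acidity and the O1 leaving group. The Lewis-acid aldol, a neutral oxidation and a thermolysis never expose C3 to base. The precursor 23 lacks four carbons and one ring.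

The one-carbon handle at C3. Aldehyde 23 is traced to Weinreb amide 22. A protected hydroxymethyl group would cost a reduction, a protection, a deprotection and an oxidation. The amide instead comes in one step from the aldol adduct, is inert through all intermediate steps, acidifies C3–H only weakly, and gives the aldehyde by one hydride transfer.

Ring C, the key disconnection. In 22 the C7–C7a and O5–C6 bonds are cut, giving dihydrofuran acid 15 and cinnamoyl sulfoxonium ylide 20. Building ring B onto a finished styrylpyranone is the obvious neighbour, but it leaves open which carbonyl oxygen closes the furan and must create both stereocentres next to a good leaving group. Here C4 and O5 both come from the carboxyl group of 15, so the fusion mode is fixed, and the stereocentres already exist. Acid 15 is monocyclic and 20 is linear. The forward step must metalate one vinylic C–H bond selectively, leave the enone of 20 alone and not disturb C4 or C5 of 15.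

Ylide. Compound 20 is cut at the bond between its carbonyl carbon and the ylide carbon, leading to the silylated cinnamic acid 18 and on to 4-hydroxycinnamic acid 16.

Carboxyl group of 15. The C3–CO2H bond of 15 is cut through trichloromethyl ketone 14 to enol ether 13. An enol ether is acylated at its β-carbon under amine buffering, and haloform cleavage then frees the acid with cold hydroxide. The alternative, formylation of a lactone followed by acid-mediated acyl-lactone rearrangement and ester saponification, would put the electron-rich benzylic C–O bond into hot acidic alcohol and the aryl silyl ethers into prolonged hydroxide.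

Enol ether. Compound 13 is the dehydration product of lactol 11, and 11 is the cyclised form of the aldehyde obtained by cleaving the terminal alkene of 8. The allyl group therefore serves as a masked CH2–CHO unit that needs no protection.

Stereocentres. Amide 8 comes from imide 7 by exchange of the auxiliary. In 7 the bond between the later C2 and C3 is cut to imide 3 and aldehyde 5. An auxiliary-controlled syn-aldol of a simple alkyl imide sets both centres in one step. The syn adduct maps onto the trans ring because the hydroxyl oxygen and the allyl carbon become ring members, leaving the aryl and carbonyl groups on opposite faces. Compound 3 comes from oxazolidinone 1 and acid chloride 2, and 5 from 3,4-dihydroxybenzaldehyde 4.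

## Roads not taken

Alternative 1: The cut is through C2–C3 and O1–C7a. The chlorotitanium enolate of the pyranon-3-ylacetyl imide A2 would add to the silylated aldehyde A3, and the aldolate oxygen would displace the 4-methoxy group of the pyranone by addition–elimination, giving A1 with ring B closed.
- Merits: both stereocentres and ring B arise in one operation from a prefabricated styrylpyranone, and the route would be about a third shorter than the chosen one. In step economy it is clearly better.
- Weak points: the enolate of A2 is a highly stabilised, vinylogous enolate that adds reluctantly to an electron-rich aldehyde and reverts easily. In A1 the C3–H bond is α to an imide and β to the pyranolate leaving group while amine and Lewis acid are still present, so E1cB opening and auxiliary-independent reclosure threaten the absolute configuration. Turning the imide into ring D needs further basic acyl substitutions at this same centre.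
- Comparison: the chosen plan sets the stereocentres on a plain alkyl imide before the leaving group exists, and keeps C3 as a weakly acidifying amide until a non-basic endgame.

Alternative 2: The cut is through C3–C3a, C2–C3 and O1–C2. Pyranone A5 and ring D aldehyde A6 would condense to the alkylidene dione A8. A chiral benzylic sulfonium ylide such as A7, of the handedness that leads to the (2S,3S) product, would add to it and the enolate oxygen would displace the sulfide in a [4+1] annulation, giving the fully protected target A4.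
- Merits: this is the shortest road. All four rings are in place after one pot, only deprotection remains, and anti displacement gives trans directly. It could halve the step count.
- Weak points: the absolute configuration rests on a stoichiometric chiral sulfide carrying a semi-stabilised, electron-rich benzyl ylide, a case where enantioselectivity depends strongly on the substrate. Acceptors such as A8 readily take up a second molecule of A5. A6 is an electron-poor aldehyde that is not trivial to make. Closure through the lactone carbonyl oxygen instead of the C4 oxygen would give the isomeric ring fusion. The doubly activated C3–H is formed under basic conditions.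
- Comparison: against the better convergence, the chosen plan sets an auxiliary aldol of established reliability and an unambiguous ring fusion.

Alternative 3: A temporary C3a–C2 bond is made and then cut. Spirocyclopropane A10 would ionise at its benzylic carbon under Sc(OTf)3, and the dione enolate oxygen would reclose on C2 (a Cloke–Wilson-type ring expansion), giving aldehyde A9.
- Merits: A9 is the tert-butyldimethylsilyl analogue of aldehyde 23, so this road would join the chosen endgame after roughly half the steps. The ring expansion of cyclopropyl 1,3-diones is known, and it delivers the trans isomer.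
- Weak points: A10 must be made as a single enantiomer at the formyl-bearing carbon by cyclopropanation of an electron-rich cinnamaldehyde, where direct closure through oxygen competes. The enolisable formyl centre must survive the Lewis acid. The aryl-bearing carbon is flanked by two acceptors, so the wrong cyclopropane bond can break. The choice between the two dione oxygens again decides the ring fusion.
- Comparison: the chosen plan pays with more steps and gains absolute control from the auxiliary, a fixed fusion mode, and a C3 substituent that stays an amide until the last stage.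

Key step: step 11

Abbreviations: TIPS = triisopropylsilyl; Ar = 3,4-bis(TIPS-oxy)phenyl; Ar′ = 4-(TIPS-oxy)phenyl. Furopyranone positions are numbered O1, C2, C3, C3a, C4, O5, C6, C7, C7a.

Remark on the chemistry: lactol 11 and aldol 26 are carried as mixtures at the centres that steps 6 and 15 remove. The styrylpyranones are handled with exclusion of light.

Step 1
Reactants: 1 (S)-4-benzyloxazolidin-2-one; 2 pent-4-enoyl chloride
Product: 3 (S)-4-benzyl-3-(pent-4-enoyl)oxazolidin-2-one
Conditions: n-BuLi, THF, −78 °C; then 2, −78 → 0 °C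
Reagents that add atoms: none
Why: N-acylation of the lithiated oxazolidinone by an acid chloride is the standard entry to Evans imides; the stereocentre of 1 is not involved.

Step 2
Reactants: 4 3,4-dihydroxybenzaldehyde
Product: 5 3,4-bis(triisopropylsilyloxy)benzaldehyde
Conditions: iPr3SiCl, imidazole, DMF, 0 °C → rt
Reagents that add atoms: chlorotriisopropylsilane, CC(C)[Si](Cl)(C(C)C)C(C)C
Why: Imidazole-mediated silylation of phenols; the bulky aryl silyl ethers resist the cold hydroxide, amine and Lewis-acid steps that follow and are removed together at the end.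

Step 3
Reactants: 3 (S)-4-benzyl-3-(pent-4-enoyl)oxazolidin-2-one; 5 3,4-bis(triisopropylsilyloxy)benzaldehyde
Product: 7 (S)-4-benzyl-3-{(S)-2-[(S)-Ar(hydroxy)methyl]pent-4-enoyl}oxazolidin-2-one, via Z-boron enolate 6 (not isolated)
Conditions: Bu2BOTf, iPr2NEt, CH2Cl2, 0 °C; then 5, −78 → 0 °C; pH 7 buffer, MeOH, H2O2, 0 °C
Reagents that add atoms: none
Why: Evans syn-aldol: the Z-boron enolate reacts through a chair transition state on the face opposite the benzyl group, which sets both new centres (S at the α-carbon, S at the carbinol) in the syn relation that becomes trans in ring B. Aryl aldehydes are standard partners.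

Step 4
Reactants: 7 (S)-4-benzyl-3-{(S)-2-[(S)-Ar(hydroxy)methyl]pent-4-enoyl}oxazolidin-2-one
Product: 8 (S)-2-[(S)-Ar(hydroxy)methyl]-N-methoxy-N-methylpent-4-enamide
Conditions: MeNH(OMe)·HCl, AlMe3, CH2Cl2, −20 → 0 °C; aq. potassium sodium tartrate
Reagents that add atoms: N,O-dimethylhydroxylamine hydrochloride, CNOC.Cl
Why: Aluminium-amide transamination of a β-hydroxy acyl oxazolidinone to the Weinreb amide; the free hydroxyl directs the aluminium reagent to the exocyclic carbonyl and the α-centre is not enolised. The auxiliary 1 is recovered.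

Step 5
Reactants: 8 (S)-2-[(S)-Ar(hydroxy)methyl]-N-methoxy-N-methylpent-4-enamide
Product: 11 (2S,3S)-2-Ar-5-hydroxy-N-methoxy-N-methyltetrahydrofuran-3-carboxamide (both C5 anomers), via 4,5-diol 9 (not isolated), via hydroxy aldehyde 10 (not isolated)
Conditions: OsO4 (cat.), NaIO4, 2,6-lutidine, 1,4-dioxane/H2O, rt
Reagents that add atoms: osmium tetroxide, O=[Os](=O)(=O)=O; sodium periodate, [Na+].[O-]I(=O)(=O)=O
Why: Lemieux–Johnson cleavage of the terminal alkene; the γ-hydroxy aldehyde closes at once to the five-membered lactol. The electron-rich arene and the benzylic alcohol are not attacked under these buffered conditions.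

Step 6
Reactants: 11 (2S,3S)-2-Ar-5-hydroxy-N-methoxy-N-methyltetrahydrofuran-3-carboxamide
Product: 13 (2S,3S)-2-Ar-N-methoxy-N-methyl-2,3-dihydrofuran-3-carboxamide, via anomeric mesylate 12 (not isolated)
Conditions: MsCl, Et3N, CH2Cl2, −40 → 40 °C; Et3N-deactivated silica
Reagents that add atoms: none
Why: Lactol dehydration through the anomeric mesylate and the derived oxocarbenium ion, as used for furanoid glycals; only the C4 methylene can lose a proton, so the enol ether forms with one regiochemistry, and triethylamine is too weak to touch the amide α-hydrogen.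

Step 7
Reactants: 13 (2S,3S)-2-Ar-N-methoxy-N-methyl-2,3-dihydrofuran-3-carboxamide
Product: 14 (2S,3S)-2-Ar-N-methoxy-N-methyl-4-(trichloroacetyl)-2,3-dihydrofuran-3-carboxamide
Conditions: Cl3CCOCl, pyridine, CH2Cl2, 0 °C → rt
Reagents that add atoms: trichloroacetyl chloride, O=C(Cl)C(Cl)(Cl)Cl
Why: Electrophilic β-acylation of a cyclic enol ether by trichloroacetyl chloride with loss of a proton from the oxocarbenium ion, a standard route to β-alkoxyvinyl trichloromethyl ketones from 2,3-dihydrofurans.

Step 8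
Reactants: 14 (2S,3S)-2-Ar-N-methoxy-N-methyl-4-(trichloroacetyl)-2,3-dihydrofuran-3-carboxamide
Product: 15 (4S,5S)-5-Ar-4-[methoxy(methyl)carbamoyl]-4,5-dihydrofuran-3-carboxylic acid
Conditions: LiOH, THF/H2O, 0 °C; then 1 M HCl to pH 3, 0 °C
Reagents that add atoms: lithium hydroxide, [Li+].[OH-]
Why: Haloform-type cleavage: hydroxide adds to the trichloromethyl ketone and expels trichloromethanide, giving the β-alkoxyacrylic acid directly. The conditions are short and cold enough for the aryl TIPS ethers and the amide α-centre.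

Step 9
Reactants: 16 (E)-4-hydroxycinnamic acid
Product: 18 (E)-3-Ar′-prop-2-enoic acid, via bis-silylated ester 17 (not isolated)
Conditions: iPr3SiCl, imidazole, DMF, rt; then K2CO3, THF/MeOH/H2O, 0 °C; aq. HCl to pH 3
Reagents that add atoms: chlorotriisopropylsilane, CC(C)[Si](Cl)(C(C)C)C(C)C
Why: Exhaustive silylation followed by selective hydrolysis of the much more labile silyl ester leaves the aryl silyl ether in place.

Step 10
Reactants: 18 (E)-3-Ar′-prop-2-enoic acid
Product: 20 (E)-1-(dimethylsulfoxonio)-2-oxo-4-Ar′-but-3-en-1-ide, via acid chloride 19 (not isolated)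
Conditions: (COCl)2, DMF (cat.), CH2Cl2, 0 °C → rt, evaporate; then (CH3)3S(O)I, KOtBu, THF, reflux then 0 °C, add 19, 0 °C → rt
Reagents that add atoms: trimethylsulfoxonium iodide, C[S+](C)(C)=O.[I-]
Why: Acylation of dimethylsulfoxonium methylide by an acid chloride, with a second equivalent of methylide acting as base, is the standard preparation of β-keto sulfoxonium ylides. Attack at the acyl chloride is far faster than conjugate addition, and the product enone is deactivated by the ylide.

Step 11
Reactants: 15 (4S,5S)-5-Ar-4-[methoxy(methyl)carbamoyl]-4,5-dihydrofuran-3-carboxylic acid; 20 (E)-1-(dimethylsulfoxonio)-2-oxo-4-Ar′-but-3-en-1-ide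
Product: 22 (2S,3S)-2-Ar-N-methoxy-N-methyl-4-oxo-6-[(E)-2-Ar′-ethenyl]-2,3-dihydro-4H-furo[3,2-c]pyran-3-carboxamide, via keto acid 21 (not isolated)
Conditions: [Cp*RhCl2]2 (5 mol %), AgSbF6 (20 mol %), NaOAc (30 mol %), 1,2-dichloroethane, 80 °C
Reagents that add atoms: none
Why: The carboxylate of 15 binds cationic Cp*-rhodium (trivalent), and acetate-assisted concerted metalation–deprotonation of the cis vinylic C–H bond (C2 of 15, the later C7a) gives a five-membered rhodacycle. Ylide 20 binds through carbon and loses dimethyl sulfoxide to form a rhodium carbene; migratory insertion and protodemetalation form C7a–C7 and give keto acid 21. Ring C then closes by 6-exo-trig addition of the carboxyl oxygen to the ketone carbonyl and loss of water (O5–C6), driven by formation of the conjugated 2-pyranone. The closest known reactions are the Cp*-rhodium-catalysed annulations of benzoic and alkenyl carboxylic acids with sulfoxonium ylides to isocoumarins and 2-pyranones. No stereocentre is formed; C4 and C5 of 15 are spectators in the acetate-buffered, weakly acidic medium, and trans is in any case the thermodynamic arrangement. Site selectivity comes from the substrate: only this one sp2 C–H bond lies cis to the carboxylate within reach of a five-membered metallacycle, and neither the aryl C–H bonds nor the Weinreb amide can form one. Chemoselectivity for the ylide carbon over the enone rests on the ylide resonance, which makes the cinnamoyl carbonyl amide-like and its β-carbon a poor acceptor.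

Step 12
Reactants: 22 (2S,3S)-2-Ar-N-methoxy-N-methyl-4-oxo-6-[(E)-2-Ar′-ethenyl]-2,3-dihydro-4H-furo[3,2-c]pyran-3-carboxamide
Product: 23 (2S,3S)-2-Ar-4-oxo-6-[(E)-2-Ar′-ethenyl]-2,3-dihydro-4H-furo[3,2-c]pyran-3-carbaldehyde
Conditions: Cp2Zr(H)Cl, THF, rt, short reaction time; filtration through silica; used at once
Reagents that add atoms: none
Why: Hydrozirconation of the amide carbonyl gives a stable zirconated hemiaminal that releases the aldehyde on work-up; this reduction of tertiary and Weinreb amides tolerates esters and lactones and needs no base, which matters for the E1cB-prone C3 centre.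

Step 13
Reactants: 24 2,2,6-trimethyl-4H-1,3-dioxin-4-one
Product: 25 trimethyl[(2,2-dimethyl-6-methylidene-6H-1,3-dioxin-4-yl)oxy]silane
Conditions: LiN(iPr)2, THF, −78 °C; Me3SiCl, −78 → 0 °C
Reagents that add atoms: chlorotrimethylsilane, C[Si](C)(C)Cl
Why: γ-Deprotonation of the dioxinone and O-silylation of the dienolate give the standard silyl dienol ether for vinylogous Mukaiyama aldol reactions.

Step 14
Reactants: 23 (2S,3S)-2-Ar-4-oxo-6-[(E)-2-Ar′-ethenyl]-2,3-dihydro-4H-furo[3,2-c]pyran-3-carbaldehyde; 25 trimethyl[(2,2-dimethyl-6-methylidene-6H-1,3-dioxin-4-yl)oxy]silane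
Product: 26 6-{2-[(2S,3R)-2-Ar-4-oxo-6-[(E)-2-Ar′-ethenyl]-2,3-dihydro-4H-furo[3,2-c]pyran-3-yl]-2-hydroxyethyl}-2,2-dimethyl-4H-1,3-dioxin-4-one (both carbinol epimers)
Conditions: BF3·OEt2, CH2Cl2, −78 °C; aq. NaHCO3
Reagents that add atoms: none
Why: Vinylogous Mukaiyama aldol: the Lewis-acid-activated aldehyde is attacked by the γ-carbon of the dienol ether. No base is present, so C3 is neither epimerised nor eliminated, and the new carbinol centre is removed in the next step. The C3 descriptor changes to R only because the substituent priorities change.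

Step 15
Reactants: 26 6-{2-[(2S,3R)-2-Ar-4-oxo-6-[(E)-2-Ar′-ethenyl]-2,3-dihydro-4H-furo[3,2-c]pyran-3-yl]-2-hydroxyethyl}-2,2-dimethyl-4H-1,3-dioxin-4-one
Product: 27 6-{2-[(2S,3S)-2-Ar-4-oxo-6-[(E)-2-Ar′-ethenyl]-2,3-dihydro-4H-furo[3,2-c]pyran-3-yl]-2-oxoethyl}-2,2-dimethyl-4H-1,3-dioxin-4-one
Conditions: Dess–Martin periodinane, CH2Cl2, 0 °C → rt
Reagents that add atoms: none
Why: Dess–Martin oxidation of a secondary alcohol to the ketone under non-basic conditions; silyl ethers, the alkene and both lactone-type rings are inert to it.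

Step 16
Reactants: 27 6-{2-[(2S,3S)-2-Ar-4-oxo-6-[(E)-2-Ar′-ethenyl]-2,3-dihydro-4H-furo[3,2-c]pyran-3-yl]-2-oxoethyl}-2,2-dimethyl-4H-1,3-dioxin-4-one
Product: 29 (2S,3S)-2-Ar-3-(4-hydroxy-2-oxo-2H-pyran-6-yl)-6-[(E)-2-Ar′-ethenyl]-2,3-dihydro-4H-furo[3,2-c]pyran-4-one, via acylketene 28 (not isolated)
Conditions: toluene (dilute), 110 °C
Reagents that add atoms: none
Why: Thermal retro-[4+2] of the dioxinone releases acetone and an acylketene, which the enol of the adjacent ketone captures to close the 4-hydroxy-2-pyranone (ring D), a standard neutral pyranone synthesis. Any enolisation towards C3 can only return the favoured trans isomer.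

Step 17
Reactants: 29 (2S,3S)-2-Ar-3-(4-hydroxy-2-oxo-2H-pyran-6-yl)-6-[(E)-2-Ar′-ethenyl]-2,3-dihydro-4H-furo[3,2-c]pyran-4-one
Product: 30 (2S,3S)-2-(3,4-dihydroxyphenyl)-3-(4-hydroxy-2-oxo-2H-pyran-6-yl)-6-[(E)-2-(4-hydroxyphenyl)ethenyl]-2,3-dihydro-4H-furo[3,2-c]pyran-4-one (CNP0330607.1)
Conditions: Bu4NF, AcOH, THF, 0 °C → rt, under argon
Reagents that add atoms: none
Why: Fluoride cleavage of the three aryl silyl ethers; the acetic acid buffer keeps the phenols and the ring D hydroxyl protonated, so no phenoxide para to C2 can expel O1 and the pyranones are not opened.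

## Compound list

1 | (S)-4-benzyloxazolidin-2-one | O=C1N[C@@H](Cc2ccccc2)CO1 | starting material
2 | pent-4-enoyl chloride | C=CCCC(=O)Cl | starting material
3 | (S)-4-benzyl-3-(pent-4-enoyl)oxazolidin-2-one | C=CCCC(=O)N1[C@@H](Cc2ccccc2)COC1=O | intermediate
4 | 3,4-dihydroxybenzaldehyde | O=Cc1ccc(O)c(O)c1 | starting material
5 | 3,4-bis(triisopropylsilyloxy)benzaldehyde | O=Cc1ccc(O[Si](C(C)C)(C(C)C)C(C)C)c(O[Si](C(C)C)(C(C)C)C(C)C)c1 | intermediate
6 | (S)-4-benzyl-3-[(Z)-1-(dibutylboryloxy)penta-1,4-dienyl]oxazolidin-2-one (Z-boron enolate of 3) | C=CC/C=C(\OB(CCCC)CCCC)N1[C@@H](Cc2ccccc2)COC1=O | intermediate (not isolated)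
7 | (S)-4-benzyl-3-{(S)-2-[(S)-[3,4-bis(TIPS-oxy)phenyl](hydroxy)methyl]pent-4-enoyl}oxazolidin-2-one | C=CC[C@H](C(=O)N1[C@@H](Cc2ccccc2)COC1=O)[C@H](O)c1ccc(O[Si](C(C)C)(C(C)C)C(C)C)c(O[Si](C(C)C)(C(C)C)C(C)C)c1 | intermediate
8 | (S)-2-{(S)-[3,4-bis(TIPS-oxy)phenyl](hydroxy)methyl}-N-methoxy-N-methylpent-4-enamide | C=CC[C@H](C(=O)N(C)OC)[C@H](O)c1ccc(O[Si](C(C)C)(C(C)C)C(C)C)c(O[Si](C(C)C)(C(C)C)C(C)C)c1 | intermediate
9 | (2S)-2-{(S)-[3,4-bis(TIPS-oxy)phenyl](hydroxy)methyl}-4,5-dihydroxy-N-methoxy-N-methylpentanamide (C4 epimers) | OCC(O)C[C@H](C(=O)N(C)OC)[C@H](O)c1ccc(O[Si](C(C)C)(C(C)C)C(C)C)c(O[Si](C(C)C)(C(C)C)C(C)C)c1 | intermediate (not isolated)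
10 | (S)-2-{(S)-[3,4-bis(TIPS-oxy)phenyl](hydroxy)methyl}-N-methoxy-N-methyl-4-oxobutanamide | O=CC[C@H](C(=O)N(C)OC)[C@H](O)c1ccc(O[Si](C(C)C)(C(C)C)C(C)C)c(O[Si](C(C)C)(C(C)C)C(C)C)c1 | intermediate (not isolated)
11 | (2S,3S)-2-[3,4-bis(TIPS-oxy)phenyl]-5-hydroxy-N-methoxy-N-methyltetrahydrofuran-3-carboxamide (C5 anomers) | CON(C)C(=O)[C@H]1CC(O)O[C@@H]1c1ccc(O[Si](C(C)C)(C(C)C)C(C)C)c(O[Si](C(C)C)(C(C)C)C(C)C)c1 | intermediate
12 | (4S,5S)-5-[3,4-bis(TIPS-oxy)phenyl]-4-[methoxy(methyl)carbamoyl]tetrahydrofuran-2-yl methanesulfonate | CON(C)C(=O)[C@H]1CC(OS(C)(=O)=O)O[C@@H]1c1ccc(O[Si](C(C)C)(C(C)C)C(C)C)c(O[Si](C(C)C)(C(C)C)C(C)C)c1 | intermediate (not isolated)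
13 | (2S,3S)-2-[3,4-bis(TIPS-oxy)phenyl]-N-methoxy-N-methyl-2,3-dihydrofuran-3-carboxamide | CON(C)C(=O)[C@H]1C=CO[C@@H]1c1ccc(O[Si](C(C)C)(C(C)C)C(C)C)c(O[Si](C(C)C)(C(C)C)C(C)C)c1 | intermediate
14 | (2S,3S)-2-[3,4-bis(TIPS-oxy)phenyl]-N-methoxy-N-methyl-4-(2,2,2-trichloroacetyl)-2,3-dihydrofuran-3-carboxamide | CON(C)C(=O)[C@H]1C(C(=O)C(Cl)(Cl)Cl)=CO[C@@H]1c1ccc(O[Si](C(C)C)(C(C)C)C(C)C)c(O[Si](C(C)C)(C(C)C)C(C)C)c1 | intermediate
15 | (4S,5S)-5-[3,4-bis(TIPS-oxy)phenyl]-4-[methoxy(methyl)carbamoyl]-4,5-dihydrofuran-3-carboxylic acid | CON(C)C(=O)[C@H]1C(C(=O)O)=CO[C@@H]1c1ccc(O[Si](C(C)C)(C(C)C)C(C)C)c(O[Si](C(C)C)(C(C)C)C(C)C)c1 | intermediate (precursor of the key step)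
16 | (E)-4-hydroxycinnamic acid | O=C(O)/C=C/c1ccc(O)cc1 | starting material
17 | triisopropylsilyl (E)-3-[4-(TIPS-oxy)phenyl]prop-2-enoate | CC(C)[Si](OC(=O)/C=C/c1ccc(O[Si](C(C)C)(C(C)C)C(C)C)cc1)(C(C)C)C(C)C | intermediate (not isolated)
18 | (E)-3-[4-(TIPS-oxy)phenyl]prop-2-enoic acid | O=C(O)/C=C/c1ccc(O[Si](C(C)C)(C(C)C)C(C)C)cc1 | intermediate
19 | (E)-3-[4-(TIPS-oxy)phenyl]prop-2-enoyl chloride | O=C(Cl)/C=C/c1ccc(O[Si](C(C)C)(C(C)C)C(C)C)cc1 | intermediate (not isolated)
20 | (E)-1-(dimethylsulfoxonio)-2-oxo-4-[4-(TIPS-oxy)phenyl]but-3-en-1-ide | C[S+](C)(=O)[CH-]C(=O)/C=C/c1ccc(O[Si](C(C)C)(C(C)C)C(C)C)cc1 | intermediate (ylide partner of the key step)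
21 | (4S,5S)-5-[3,4-bis(TIPS-oxy)phenyl]-4-[methoxy(methyl)carbamoyl]-2-{(E)-2-oxo-4-[4-(TIPS-oxy)phenyl]but-3-enyl}-4,5-dihydrofuran-3-carboxylic acid | CON(C)C(=O)[C@H]1C(C(=O)O)=C(CC(=O)/C=C/c2ccc(O[Si](C(C)C)(C(C)C)C(C)C)cc2)O[C@@H]1c1ccc(O[Si](C(C)C)(C(C)C)C(C)C)c(O[Si](C(C)C)(C(C)C)C(C)C)c1 | intermediate (not isolated)
22 | (2S,3S)-2-[3,4-bis(TIPS-oxy)phenyl]-N-methoxy-N-methyl-4-oxo-6-{(E)-2-[4-(TIPS-oxy)phenyl]ethenyl}-2,3-dihydro-4H-furo[3,2-c]pyran-3-carboxamide | CON(C)C(=O)[C@H]1c2c(cc(/C=C/c3ccc(O[Si](C(C)C)(C(C)C)C(C)C)cc3)oc2=O)O[C@@H]1c1ccc(O[Si](C(C)C)(C(C)C)C(C)C)c(O[Si](C(C)C)(C(C)C)C(C)C)c1 | intermediate (product of the key step)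
23 | (2S,3S)-2-[3,4-bis(TIPS-oxy)phenyl]-4-oxo-6-{(E)-2-[4-(TIPS-oxy)phenyl]ethenyl}-2,3-dihydro-4H-furo[3,2-c]pyran-3-carbaldehyde | O=C[C@H]1c2c(cc(/C=C/c3ccc(O[Si](C(C)C)(C(C)C)C(C)C)cc3)oc2=O)O[C@@H]1c1ccc(O[Si](C(C)C)(C(C)C)C(C)C)c(O[Si](C(C)C)(C(C)C)C(C)C)c1 | intermediate
24 | 2,2,6-trimethyl-4H-1,3-dioxin-4-one | CC1=CC(=O)OC(C)(C)O1 | starting material
25 | trimethyl[(2,2-dimethyl-6-methylidene-6H-1,3-dioxin-4-yl)oxy]silane | C=C1C=C(O[Si](C)(C)C)OC(C)(C)O1 | intermediate
26 | 6-{2-[(2S,3R)-2-[3,4-bis(TIPS-oxy)phenyl]-4-oxo-6-{(E)-2-[4-(TIPS-oxy)phenyl]ethenyl}-2,3-dihydro-4H-furo[3,2-c]pyran-3-yl]-2-hydroxyethyl}-2,2-dimethyl-4H-1,3-dioxin-4-one (carbinol epimers) | CC1(C)OC(=O)C=C(CC(O)[C@H]2c3c(cc(/C=C/c4ccc(O[Si](C(C)C)(C(C)C)C(C)C)cc4)oc3=O)O[C@@H]2c2ccc(O[Si](C(C)C)(C(C)C)C(C)C)c(O[Si](C(C)C)(C(C)C)C(C)C)c2)O1 | intermediate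
27 | 6-{2-[(2S,3S)-2-[3,4-bis(TIPS-oxy)phenyl]-4-oxo-6-{(E)-2-[4-(TIPS-oxy)phenyl]ethenyl}-2,3-dihydro-4H-furo[3,2-c]pyran-3-yl]-2-oxoethyl}-2,2-dimethyl-4H-1,3-dioxin-4-one | CC1(C)OC(=O)C=C(CC(=O)[C@H]2c3c(cc(/C=C/c4ccc(O[Si](C(C)C)(C(C)C)C(C)C)cc4)oc3=O)O[C@@H]2c2ccc(O[Si](C(C)C)(C(C)C)C(C)C)c(O[Si](C(C)C)(C(C)C)C(C)C)c2)O1 | intermediate
28 | 5-[(2S,3S)-2-[3,4-bis(TIPS-oxy)phenyl]-4-oxo-6-{(E)-2-[4-(TIPS-oxy)phenyl]ethenyl}-2,3-dihydro-4H-furo[3,2-c]pyran-3-yl]pent-1-ene-1,3,5-trione (acylketene) | O=C=CC(=O)CC(=O)[C@H]1c2c(cc(/C=C/c3ccc(O[Si](C(C)C)(C(C)C)C(C)C)cc3)oc2=O)O[C@@H]1c1ccc(O[Si](C(C)C)(C(C)C)C(C)C)c(O[Si](C(C)C)(C(C)C)C(C)C)c1 | intermediate (not isolated)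
29 | (2S,3S)-2-[3,4-bis(TIPS-oxy)phenyl]-3-(4-hydroxy-2-oxo-2H-pyran-6-yl)-6-{(E)-2-[4-(TIPS-oxy)phenyl]ethenyl}-2,3-dihydro-4H-furo[3,2-c]pyran-4-one | O=c1cc(O)cc([C@H]2c3c(cc(/C=C/c4ccc(O[Si](C(C)C)(C(C)C)C(C)C)cc4)oc3=O)O[C@@H]2c2ccc(O[Si](C(C)C)(C(C)C)C(C)C)c(O[Si](C(C)C)(C(C)C)C(C)C)c2)o1 | intermediate
30 | (2S,3S)-2-(3,4-dihydroxyphenyl)-3-(4-hydroxy-2-oxo-2H-pyran-6-yl)-6-[(E)-2-(4-hydroxyphenyl)ethenyl]-2,3-dihydro-4H-furo[3,2-c]pyran-4-one | O=c1cc(O)cc([C@H]2c3c(cc(/C=C/c4ccc(O)cc4)oc3=O)O[C@@H]2c2ccc(O)c(O)c2)o1 | target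

## Step count and least certain steps

Total: 17 steps. Longest linear sequence: 13 steps (steps 1, 3–8, 11, 12, 14–17, from 1 and 2). The side branches are steps 2, 9–10 and 13.

Step 11 (key step). The documented scope covers aryl and simple alkenyl acids and mostly aryl or alkyl ylides; an oxygen-bearing vinylic C–H bond and an alkenyl ylide stretch it. The most likely failures are diversion of ylide 20 through its enone (carbene dimerisation, conjugate addition of the carboxylate or of the rhodacycle) and protodecarboxylation of 15 outrunning a slow metalation. The fallback keeps the ring C bonds but builds the styryl group afterwards. From 15, the same annulation is run with the simple methyl-ketone ylide 1-(dimethylsulfoxonio)-2-oxopropan-1-ide F1, prepared from acetic anhydride and dimethylsulfoxonium methylide; this is the best-precedented ylide class, has no enone and can be used in excess. It gives the 6-methyl furopyranone F2. The 6-methyl group, the most accessible acidic site, is deprotonated with LiN(SiMe3)2 at −78 °C and added to commercial 4-(triisopropylsilyloxy)benzaldehyde, giving the vinylogous aldol adduct F3. Dehydration with MsCl and Et3N leads back to 22.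

Step 6. The anomeric mesylate may collapse to the chloride or be captured by the amide oxygen instead of eliminating, and the acid-labile 2-aryl enol ether 13 may hydrolyse or oligomerise on isolation. Fallback: from 11, the lactol is converted with methanol and pyridinium p-toluenesulfonate into the methyl acetal F4, which is treated directly with Cl3CCOCl and pyridine. The acetal loses methanol in the flask and the enol ether is C-acylated as it forms, so the route is rejoined at 14 without handling 13.

Step 7. C-acylation at C4, next to the amide-bearing C3, may be slow, so that addition of HCl to the enol ether competes. Fallback: from 13, Vilsmeier–Haack formylation (POCl3, DMF; aq. NaOAc) gives the 4-formyl dihydrofuran F5, a smaller electrophile being used. Pinnick oxidation (NaClO2, NaH2PO4, 2-methylbut-2-ene) of this β-alkoxy enal gives acid 15 directly, bypassing 14.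

Step 12. Hydride transfer to the ring C lactone or hydrozirconation of the styryl double bond may compete with reduction of the hindered amide. Aldehyde 23 may also enolise on work-up and then lose O1 by E1cB elimination, which would erase both stereocentres. Fallback: from 22, the aldehyde stage is skipped. The Weinreb amide is added to the lithium dienolate of 24 (LiN(SiMe3)2, THF, −78 °C), and acylation at the γ-carbon gives 27 directly, bypassing 23 and 26. This fallback is itself exposed to enolisation at C3 and is therefore kept as the second choice.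

Step 14. The Lewis acid may ionise the benzylic C2–O1 bond, the dienol ether may react at its α-carbon, or 23 may decompose before it is used. Fallback: from 23, Pinnick oxidation gives the carboxylic acid F6 and oxalyl chloride gives the acid chloride F7. Mukaiyama-type γ-acylation of 25 by F7 without added base rejoins the route at 27.

## Further compounds

F1 | step 11 | 1-(dimethylsulfoxonio)-2-oxopropan-1-ide | CC(=O)[CH-][S+](C)(C)=O
F2 | step 11 | (2S,3S)-2-[3,4-bis(TIPS-oxy)phenyl]-N-methoxy-N,6-dimethyl-4-oxo-2,3-dihydro-4H-furo[3,2-c]pyran-3-carboxamide | CON(C)C(=O)[C@H]1c2c(cc(C)oc2=O)O[C@@H]1c1ccc(O[Si](C(C)C)(C(C)C)C(C)C)c(O[Si](C(C)C)(C(C)C)C(C)C)c1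
F3 | step 11 | (2S,3S)-2-[3,4-bis(TIPS-oxy)phenyl]-6-{2-hydroxy-2-[4-(TIPS-oxy)phenyl]ethyl}-N-methoxy-N-methyl-4-oxo-2,3-dihydro-4H-furo[3,2-c]pyran-3-carboxamide (carbinol epimers) | CON(C)C(=O)[C@H]1c2c(cc(CC(O)c3ccc(O[Si](C(C)C)(C(C)C)C(C)C)cc3)oc2=O)O[C@@H]1c1ccc(O[Si](C(C)C)(C(C)C)C(C)C)c(O[Si](C(C)C)(C(C)C)C(C)C)c1
F4 | step 6 | (2S,3S)-2-[3,4-bis(TIPS-oxy)phenyl]-N,5-dimethoxy-N-methyltetrahydrofuran-3-carboxamide (C5 anomers) | CON(C)C(=O)[C@H]1CC(OC)O[C@@H]1c1ccc(O[Si](C(C)C)(C(C)C)C(C)C)c(O[Si](C(C)C)(C(C)C)C(C)C)c1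
F5 | step 7 | (2S,3S)-2-[3,4-bis(TIPS-oxy)phenyl]-4-formyl-N-methoxy-N-methyl-2,3-dihydrofuran-3-carboxamide | CON(C)C(=O)[C@H]1C(C=O)=CO[C@@H]1c1ccc(O[Si](C(C)C)(C(C)C)C(C)C)c(O[Si](C(C)C)(C(C)C)C(C)C)c1
F0 | step 12 | none | none
F6 | step 14 | (2S,3S)-2-[3,4-bis(TIPS-oxy)phenyl]-4-oxo-6-{(E)-2-[4-(TIPS-oxy)phenyl]ethenyl}-2,3-dihydro-4H-furo[3,2-c]pyran-3-carboxylic acid | OC(=O)[C@H]1c2c(cc(/C=C/c3ccc(O[Si](C(C)C)(C(C)C)C(C)C)cc3)oc2=O)O[C@@H]1c1ccc(O[Si](C(C)C)(C(C)C)C(C)C)c(O[Si](C(C)C)(C(C)C)C(C)C)c1
F7 | step 14 | (2S,3S)-2-[3,4-bis(TIPS-oxy)phenyl]-4-oxo-6-{(E)-2-[4-(TIPS-oxy)phenyl]ethenyl}-2,3-dihydro-4H-furo[3,2-c]pyran-3-carbonyl chloride | ClC(=O)[C@H]1c2c(cc(/C=C/c3ccc(O[Si](C(C)C)(C(C)C)C(C)C)cc3)oc2=O)O[C@@H]1c1ccc(O[Si](C(C)C)(C(C)C)C(C)C)c(O[Si](C(C)C)(C(C)C)C(C)C)c1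
A1 | alternative 1 | (2S,3S)-2-[3,4-bis(tert-butyldimethylsilyloxy)phenyl]-3-{[(S)-4-benzyl-2-oxooxazolidin-3-yl]carbonyl}-6-{(E)-2-[4-(tert-butyldimethylsilyloxy)phenyl]ethenyl}-2,3-dihydro-4H-furo[3,2-c]pyran-4-one | O=C([C@H]1c2c(cc(/C=C/c3ccc(O[Si](C)(C)C(C)(C)C)cc3)oc2=O)O[C@@H]1c1ccc(O[Si](C)(C)C(C)(C)C)c(O[Si](C)(C)C(C)(C)C)c1)N1[C@@H](Cc2ccccc2)COC1=O
A2 | alternative 1 | (S)-4-benzyl-3-{2-[4-methoxy-2-oxo-6-{(E)-2-[4-(tert-butyldimethylsilyloxy)phenyl]ethenyl}-2H-pyran-3-yl]acetyl}oxazolidin-2-one | COc1cc(/C=C/c2ccc(O[Si](C)(C)C(C)(C)C)cc2)oc(=O)c1CC(=O)N1[C@@H](Cc2ccccc2)COC1=O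
A3 | alternative 1 | 3,4-bis(tert-butyldimethylsilyloxy)benzaldehyde | O=Cc1ccc(O[Si](C)(C)C(C)(C)C)c(O[Si](C)(C)C(C)(C)C)c1
A4 | alternative 2 | (2S,3S)-2-[3,4-bis(tert-butyldimethylsilyloxy)phenyl]-3-[4-(methoxymethoxy)-2-oxo-2H-pyran-6-yl]-6-{(E)-2-[4-(tert-butyldimethylsilyloxy)phenyl]ethenyl}-2,3-dihydro-4H-furo[3,2-c]pyran-4-one | O=c1cc(OCOC)cc([C@H]2c3c(cc(/C=C/c4ccc(O[Si](C)(C)C(C)(C)C)cc4)oc3=O)O[C@@H]2c2ccc(O[Si](C)(C)C(C)(C)C)c(O[Si](C)(C)C(C)(C)C)c2)o1
A5 | alternative 2 | 4-hydroxy-6-{(E)-2-[4-(tert-butyldimethylsilyloxy)phenyl]ethenyl}-2H-pyran-2-one | O=c1cc(O)cc(/C=C/c2ccc(O[Si](C)(C)C(C)(C)C)cc2)o1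
A6 | alternative 2 | 4-(methoxymethoxy)-2-oxo-2H-pyran-6-carbaldehyde | COCOc1cc(C=O)oc(=O)c1
A7 | alternative 2 | [3,4-bis(tert-butyldimethylsilyloxy)phenyl](trans-2,5-dimethylthiolan-1-ium-1-yl)methanide (single enantiomer, hand of the thiolane not drawn) | CC1CCC(C)[S+]1[CH-]c1ccc(O[Si](C)(C)C(C)(C)C)c(O[Si](C)(C)C(C)(C)C)c1
A8 | alternative 2 | 3-{[4-(methoxymethoxy)-2-oxo-2H-pyran-6-yl]methylidene}-6-{(E)-2-[4-(tert-butyldimethylsilyloxy)phenyl]ethenyl}-2H-pyran-2,4(3H)-dione (exocyclic alkene geometry open) | COCOc1cc(C=C2C(=O)C=C(/C=C/c3ccc(O[Si](C)(C)C(C)(C)C)cc3)OC2=O)oc(=O)c1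
A9 | alternative 3 | (2S,3S)-2-[3,4-bis(tert-butyldimethylsilyloxy)phenyl]-4-oxo-6-{(E)-2-[4-(tert-butyldimethylsilyloxy)phenyl]ethenyl}-2,3-dihydro-4H-furo[3,2-c]pyran-3-carbaldehyde | O=C[C@H]1c2c(cc(/C=C/c3ccc(O[Si](C)(C)C(C)(C)C)cc3)oc2=O)O[C@@H]1c1ccc(O[Si](C)(C)C(C)(C)C)c(O[Si](C)(C)C(C)(C)C)c1
A10 | alternative 3 | (2R)-1-[3,4-bis(tert-butyldimethylsilyloxy)phenyl]-4,8-dioxo-6-{(E)-2-[4-(tert-butyldimethylsilyloxy)phenyl]ethenyl}-5-oxaspiro[2.5]oct-6-ene-2-carbaldehyde (configuration at C1 and at the spiro atom open) | O=C[C@@H]1C(c2ccc(O[Si](C)(C)C(C)(C)C)c(O[Si](C)(C)C(C)(C)C)c2)C12C(=O)C=C(/C=C/c1ccc(O[Si](C)(C)C(C)(C)C)cc1)OC2=O
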